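**Plan**

- Retrosynthetic cuts, in order: the flavanone C2–aryl bond; the flavanone O1–C2–C3 unit and the acetyl C–C bond at flavanone C4a (back to an aryl bromide); O1–C2 and C4–C4a of flavone ring C (back to phloroglucinol and an α-aryl β-ketoester); the ketoester C2–C3 bond and its benzylic carbon (back to 4-methoxybenzoyl chloride and a formylated 3,5-bis(benzyloxy)phenol).
- Enabling feature: flavone ring A (C4a to C8a, with oxygens on C5, C7 and C8a) is a phloroglucinol. Its three ring carbons and three oxygens are equivalent until ring C exists, so C4 can be attached to any ring carbon and either neighbouring oxygen can close O1–C2.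
- Forward order: the fully substituted aryl ring is built first (formylation, silylation, bromination, one-carbon homologation, aroylation). Rings A and C of the flavone then arise in one thermal condensation. 7-O-Methylation, desilylation and acetylation at the bromine follow, and the second pyranone ring is closed through an enaminone.
- Stereochemistry: the only stereocentre, flavanone C2, is set as (R) by ligand-controlled palladium-catalysed conjugate addition of an arylboronic acid to the chromone. Only a neutral hydrogenolysis follows it.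
- Protecting groups: benzyl on the three phenols released at the end, triisopropylsilyl on the oxygen that becomes flavanone O1, and bromine as placeholder for the acetyl group.

Key step: step 8

Assumption: the target string fixes only flavanone C2; the tetra-ortho-substituted biaryl bond between flavone C3 and flavanone C6 is treated as stereochemically undefined, so intermediates may appear as rotamer mixtures and no axial control is attempted.

**Route**

Step 1
Reactants: 1 3,5-bis(benzyloxy)phenol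
Product: 3 2,6-bis(benzyloxy)-4-hydroxybenzaldehyde, via aryl iminium chloride 2 (not isolated)
Conditions: POCl3 (1.3 equiv), DMF, 0 °C → rt; then H2O, 0 °C → rt
Reagents that add atoms: N,N-dimethylformamide CN(C)C=O; water O
Why: Vilsmeier–Haack formylation, which with 3,5-dialkoxyphenols is known to favour the carbon para to the free hydroxyl; the iminium salt is hydrolysed on work-up and the minor ortho isomer should be removable by crystallisation or chromatography.

Step 2
Reactants: 3 2,6-bis(benzyloxy)-4-hydroxybenzaldehyde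
Product: 4 2,6-bis(benzyloxy)-4-[(triisopropylsilyl)oxy]benzaldehyde
Conditions: i-Pr3SiCl, imidazole, DMF, rt
Reagents that add atoms: chlorotriisopropylsilane CC(C)[Si](Cl)(C(C)C)C(C)C
Why: Standard silylation of an acidic phenol; the bulky silyl ether should withstand ylides, amide bases and neutral heat and can later be removed by fluoride without touching benzyl ethers.

Step 3
Reactants: 4 2,6-bis(benzyloxy)-4-[(triisopropylsilyl)oxy]benzaldehyde
Product: 5 2,6-bis(benzyloxy)-3-bromo-4-[(triisopropylsilyl)oxy]benzaldehyde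
Conditions: NBS (1.0 equiv), MeCN, 0 °C → rt, dark
Reagents that add atoms: N-bromosuccinimide O=C1CCC(=O)N1Br
Why: Electrophilic aromatic bromination at the only kind of free ring position (the two are equivalent), with the formyl group moderating reactivity so that monobromination can be held; the bromine marks the carbon that later carries the flavanone carbonyl.

Step 4
Reactants: 5 2,6-bis(benzyloxy)-3-bromo-4-[(triisopropylsilyl)oxy]benzaldehyde
Product: 6 [3,5-bis(benzyloxy)-2-bromo-4-(2-methoxyethenyl)phenoxy]triisopropylsilane (E/Z mixture)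
Conditions: MeOCH2PPh3Cl, KOt-Bu, THF, 0 °C → rt
Reagents that add atoms: (methoxymethyl)triphenylphosphonium chloride COC[P+](c1ccccc1)(c1ccccc1)c1ccccc1.[Cl-]
Why: Wittig methoxymethylenation with a reactive non-stabilised ylide, which adds even to di-ortho-substituted electron-rich benzaldehydes and delivers the one-carbon-extended aldehyde in masked form.

Step 5
Reactants: 6 [3,5-bis(benzyloxy)-2-bromo-4-(2-methoxyethenyl)phenoxy]triisopropylsilane
Product: 8 2-{2,6-bis(benzyloxy)-3-bromo-4-[(triisopropylsilyl)oxy]phenyl}acetic acid, via arylacetaldehyde 7 (not isolated)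
Conditions: 1 M HCl, THF, rt; extractive work-up, crude 7 taken on; NaClO2, NaH2PO4, 2-methyl-2-butene (large excess), t-BuOH/H2O, 0 °C → rt
Reagents that add atoms: water O; sodium chlorite [Na+].[O-]Cl=O
Why: Acid hydrolysis of the enol ether followed at once by Pinnick (Lindgren–Kraus) oxidation of the sensitive arylacetaldehyde, with excess 2-methyl-2-butene trapping hypochlorous acid so that the electron-rich ring is not chlorinated.

Step 6
Reactants: 8 2-{2,6-bis(benzyloxy)-3-bromo-4-[(triisopropylsilyl)oxy]phenyl}acetic acid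
Product: 9 methyl 2-{2,6-bis(benzyloxy)-3-bromo-4-[(triisopropylsilyl)oxy]phenyl}acetate
Conditions: Me3SiCHN2, MeOH/toluene, 0 °C → rt
Reagents that add atoms: trimethylsilyldiazomethane C[Si](C)(C)C=[N+]=[N-]
Why: Esterification of a carboxylic acid with trimethylsilyldiazomethane in methanol, a neutral method that leaves the aryl silyl ether intact.

Step 7
Reactants: 9 methyl 2-{2,6-bis(benzyloxy)-3-bromo-4-[(triisopropylsilyl)oxy]phenyl}acetate; 10 4-methoxybenzoyl chloride
Product: 12 methyl 2-{2,6-bis(benzyloxy)-3-bromo-4-[(triisopropylsilyl)oxy]phenyl}-3-(4-methoxyphenyl)-3-oxopropanoate (racemic), via lithium ester enolate 11 (not isolated)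
Conditions: LiN(SiMe3)2 (2.2 equiv), THF, −78 °C; then 10 (1.1 equiv), −78 → 0 °C; aq. NH4Cl
Reagents that add atoms: none
Why: Crossed Claisen-type C-acylation of a lithium ester enolate with an aroyl chloride, run with two equivalents of base because the β-ketoester product is deprotonated as it forms.

Step 8
Reactants: 12 methyl 2-{2,6-bis(benzyloxy)-3-bromo-4-[(triisopropylsilyl)oxy]phenyl}-3-(4-methoxyphenyl)-3-oxopropanoate; 13 phloroglucinol
Product: 16 3-{2,6-bis(benzyloxy)-3-bromo-4-[(triisopropylsilyl)oxy]phenyl}-5,7-dihydroxy-2-(4-methoxyphenyl)-4H-chromen-4-one, via aroylketene 14 (not isolated), via hydroxyaryl diketone 15 (not isolated)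
Conditions: anhydrous 13 (3 equiv), neat melt, 240 °C, Ar stream, 15–30 min (microwave or sand bath)
Reagents that add atoms: none
Why: On heating, 12 loses methanol to give the α-aryl aroylketene 14, which is captured at its ketene carbon by a ring carbon of phloroglucinol (directly, or through the aryl ester and an O-to-C acyl shift) to form C4–C4a and, after tautomerisation, the hydroxyaryl diketone 15. An ortho hydroxyl of 15 then adds to the anisoyl ketone in a 6-exo-trig closure and the hemiketal loses water, which forms O1–C2 and closes pyranone ring C. The closest known reaction is the Mentzer thermal chromone synthesis from phenols and β-ketoesters, which is documented for α-substituted ketoesters and, in short high-temperature or microwave runs, for phloroglucinol. No stereocentre is created and the one in 12 is erased. The step needs chromone rather than 4-arylcoumarin formation and only one annulation: the absence of acid, the weakly electrophilic aryl ketone and the α-aryl group all send the arene carbon to the ketene carbon, the threefold symmetry of phloroglucinol removes any regiochemical choice, and excess phloroglucinol together with deactivation by the first acyl group should stop the reaction after one pyranone ring. The silyl ether, benzyl ethers and aryl bromide are expected to survive the short acid-free heating.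

Step 9
Reactants: 16 3-{2,6-bis(benzyloxy)-3-bromo-4-[(triisopropylsilyl)oxy]phenyl}-5,7-dihydroxy-2-(4-methoxyphenyl)-4H-chromen-4-one
Product: 17 3-{2,6-bis(benzyloxy)-3-bromo-4-[(triisopropylsilyl)oxy]phenyl}-5-hydroxy-7-methoxy-2-(4-methoxyphenyl)-4H-chromen-4-one
Conditions: Me3SiCHN2 (1.2 equiv), i-Pr2NEt, MeOH/MeCN, 0 °C → rt
Reagents that add atoms: trimethylsilyldiazomethane C[Si](C)(C)C=[N+]=[N-]
Why: Chemoselective O-methylation of a phenol with trimethylsilyldiazomethane: the 7-hydroxyl is the acidic free phenol, whereas the 5-hydroxyl is hydrogen-bonded to the C4 carbonyl and should not react, and the nearly neutral medium spares the silyl ether.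

Step 10
Reactants: 17 3-{2,6-bis(benzyloxy)-3-bromo-4-[(triisopropylsilyl)oxy]phenyl}-5-hydroxy-7-methoxy-2-(4-methoxyphenyl)-4H-chromen-4-one
Product: 18 3-[2,6-bis(benzyloxy)-3-bromo-4-hydroxyphenyl]-5-hydroxy-7-methoxy-2-(4-methoxyphenyl)-4H-chromen-4-one
Conditions: Bu4NF (1.1 equiv), AcOH (1.1 equiv), THF, 0 °C
Reagents that add atoms: none
Why: Fluoride-induced cleavage of an aryl silyl ether, buffered with acetic acid; benzyl and methyl ethers and the aryl bromide are inert, and removing the bulky silyl group also opens up the bromide for the next coupling.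

Step 11
Reactants: 18 3-[2,6-bis(benzyloxy)-3-bromo-4-hydroxyphenyl]-5-hydroxy-7-methoxy-2-(4-methoxyphenyl)-4H-chromen-4-one
Product: 20 3-[3-acetyl-2,6-bis(benzyloxy)-4-hydroxyphenyl]-5-hydroxy-7-methoxy-2-(4-methoxyphenyl)-4H-chromen-4-one, via ethoxyvinyl arene 19 (not isolated)
Conditions: CH2=C(OEt)SnBu3 (1.5 equiv), PdCl2(PPh3)2 (10 mol%; divalent palladium precatalyst, reduced in situ to zerovalent palladium), toluene, 105 °C; then 1 M HCl, THF, rt
Reagents that add atoms: tributyl(1-ethoxyethenyl)stannane CCOC(=C)[Sn](CCCC)(CCCC)CCCC; water O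
Why: Stille coupling of the aryl bromide with an acetyl anion equivalent, followed by acid hydrolysis of the enol ether to the methyl ketone, which places the acetyl group ortho to the free phenol without any Lewis acid that could cleave benzyl ethers.

Step 12
Reactants: 20 3-[3-acetyl-2,6-bis(benzyloxy)-4-hydroxyphenyl]-5-hydroxy-7-methoxy-2-(4-methoxyphenyl)-4H-chromen-4-one
Product: 22 5,7-bis(benzyloxy)-6-[5-hydroxy-7-methoxy-2-(4-methoxyphenyl)-4-oxo-4H-chromen-3-yl]-4H-chromen-4-one, via enaminone 21 (not isolated)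
Conditions: Me2NCH(OMe)2 (3 equiv), toluene, 90 °C; evaporate; conc. HCl, CH2Cl2, rt
Reagents that add atoms: N,N-dimethylformamide dimethyl acetal COC(OC)N(C)C
Why: Enaminone route to chromones: the methyl ketone condenses with the formamide acetal and the ortho phenol then adds to the enaminone under acid with loss of dimethylamine; both remaining phenols are hydrogen-bonded to carbonyls and should not be methylated by the acetal.

Step 13
Reactants: 22 5,7-bis(benzyloxy)-6-[5-hydroxy-7-methoxy-2-(4-methoxyphenyl)-4-oxo-4H-chromen-3-yl]-4H-chromen-4-one; 23 [4-(benzyloxy)phenyl]boronic acid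
Product: 24 (2R)-5,7-bis(benzyloxy)-2-[4-(benzyloxy)phenyl]-6-[5-hydroxy-7-methoxy-2-(4-methoxyphenyl)-4-oxo-4H-chromen-3-yl]-2,3-dihydro-4H-chromen-4-one
Conditions: 23 (2 equiv), Pd(OCOCF3)2 (10 mol%, divalent palladium), (S)-4-tert-butyl-2-(pyridin-2-yl)-4,5-dihydrooxazole (12 mol%), NH4PF6 (30 mol%), H2O (5 equiv), ClCH2CH2Cl, 60 °C
Reagents that add atoms: none
Why: Palladium-catalysed enantioselective conjugate addition of an arylboronic acid to a chromone, in which the cationic arylpalladium complex of the (S)-pyridine-oxazoline ligand carbopalladates C2=C3 from the face left open by the tert-butyl group (expected, by analogy with cyclic enones, to give 2R, with the (R)-ligand as remedy if the sense proves opposite) and water protonates the palladium enolate; the tetrasubstituted flavone double bond cannot compete.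

Step 14
Reactants: 24 (2R)-5,7-bis(benzyloxy)-2-[4-(benzyloxy)phenyl]-6-[5-hydroxy-7-methoxy-2-(4-methoxyphenyl)-4-oxo-4H-chromen-3-yl]-2,3-dihydro-4H-chromen-4-one
Product: 25 (2R)-5,7-dihydroxy-2-(4-hydroxyphenyl)-6-[5-hydroxy-7-methoxy-2-(4-methoxyphenyl)-4-oxo-4H-chromen-3-yl]-2,3-dihydro-4H-chromen-4-one (CNP0292254.1)
Conditions: H2 (1 atm), 10% Pd/C, EtOAc/MeOH, rt, stopped at full debenzylation
Reagents that add atoms: none
Why: Hydrogenolysis of three benzyl aryl ethers under neutral conditions, which avoids the acid- or base-induced opening to the chalcone that would racemise C2 or shift the flavanone to its 8-linked isomer.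

**Compound list**

1 | 3,5-bis(benzyloxy)phenol | Oc1cc(OCc2ccccc2)cc(OCc2ccccc2)c1 | starting material
2 | N-{[2,6-bis(benzyloxy)-4-hydroxyphenyl]methylidene}-N-methylmethanaminium chloride | C[N+](C)=Cc1c(OCc2ccccc2)cc(O)cc1OCc1ccccc1.[Cl-] | intermediate (not isolated)
3 | 2,6-bis(benzyloxy)-4-hydroxybenzaldehyde | O=Cc1c(OCc2ccccc2)cc(O)cc1OCc1ccccc1 | intermediate
4 | 2,6-bis(benzyloxy)-4-[(triisopropylsilyl)oxy]benzaldehyde | O=Cc1c(OCc2ccccc2)cc(O[Si](C(C)C)(C(C)C)C(C)C)cc1OCc1ccccc1 | intermediate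
5 | 2,6-bis(benzyloxy)-3-bromo-4-[(triisopropylsilyl)oxy]benzaldehyde | O=Cc1c(OCc2ccccc2)cc(O[Si](C(C)C)(C(C)C)C(C)C)c(Br)c1OCc1ccccc1 | intermediate
6 | [3,5-bis(benzyloxy)-2-bromo-4-(2-methoxyethenyl)phenoxy]triisopropylsilane (E/Z mixture) | COC=Cc1c(OCc2ccccc2)cc(O[Si](C(C)C)(C(C)C)C(C)C)c(Br)c1OCc1ccccc1 | intermediate
7 | 2-{2,6-bis(benzyloxy)-3-bromo-4-[(triisopropylsilyl)oxy]phenyl}acetaldehyde | O=CCc1c(OCc2ccccc2)cc(O[Si](C(C)C)(C(C)C)C(C)C)c(Br)c1OCc1ccccc1 | intermediate (not isolated)
8 | 2-{2,6-bis(benzyloxy)-3-bromo-4-[(triisopropylsilyl)oxy]phenyl}acetic acid | OC(=O)Cc1c(OCc2ccccc2)cc(O[Si](C(C)C)(C(C)C)C(C)C)c(Br)c1OCc1ccccc1 | intermediate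
9 | methyl 2-{2,6-bis(benzyloxy)-3-bromo-4-[(triisopropylsilyl)oxy]phenyl}acetate | COC(=O)Cc1c(OCc2ccccc2)cc(O[Si](C(C)C)(C(C)C)C(C)C)c(Br)c1OCc1ccccc1 | intermediate
10 | 4-methoxybenzoyl chloride | COc1ccc(C(=O)Cl)cc1 | starting material
11 | lithium enolate of 9 (lithium 2-aryl-1-methoxyethen-1-olate) | [Li+].COC([O-])=Cc1c(OCc2ccccc2)cc(O[Si](C(C)C)(C(C)C)C(C)C)c(Br)c1OCc1ccccc1 | intermediate (not isolated)
12 | methyl 2-{2,6-bis(benzyloxy)-3-bromo-4-[(triisopropylsilyl)oxy]phenyl}-3-(4-methoxyphenyl)-3-oxopropanoate (racemic, enolisable) | COC(=O)C(C(=O)c1ccc(OC)cc1)c1c(OCc2ccccc2)cc(O[Si](C(C)C)(C(C)C)C(C)C)c(Br)c1OCc1ccccc1 | intermediate (key-step precursor)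
13 | phloroglucinol (benzene-1,3,5-triol) | Oc1cc(O)cc(O)c1 | starting material
14 | 2-{2,6-bis(benzyloxy)-3-bromo-4-[(triisopropylsilyl)oxy]phenyl}-3-(4-methoxyphenyl)-3-oxoprop-1-en-1-one (aroylketene) | O=C=C(C(=O)c1ccc(OC)cc1)c1c(OCc2ccccc2)cc(O[Si](C(C)C)(C(C)C)C(C)C)c(Br)c1OCc1ccccc1 | intermediate (not isolated)
15 | 2-{2,6-bis(benzyloxy)-3-bromo-4-[(triisopropylsilyl)oxy]phenyl}-1-(4-methoxyphenyl)-3-(2,4,6-trihydroxyphenyl)propane-1,3-dione | COc1ccc(C(=O)C(C(=O)c2c(O)cc(O)cc2O)c2c(OCc3ccccc3)cc(O[Si](C(C)C)(C(C)C)C(C)C)c(Br)c2OCc2ccccc2)cc1 | intermediate (not isolated)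
16 | 3-{2,6-bis(benzyloxy)-3-bromo-4-[(triisopropylsilyl)oxy]phenyl}-5,7-dihydroxy-2-(4-methoxyphenyl)-4H-chromen-4-one | COc1ccc(-c2oc3cc(O)cc(O)c3c(=O)c2-c2c(OCc3ccccc3)cc(O[Si](C(C)C)(C(C)C)C(C)C)c(Br)c2OCc2ccccc2)cc1 | intermediate (key-step product)
17 | 3-{2,6-bis(benzyloxy)-3-bromo-4-[(triisopropylsilyl)oxy]phenyl}-5-hydroxy-7-methoxy-2-(4-methoxyphenyl)-4H-chromen-4-one | COc1ccc(-c2oc3cc(OC)cc(O)c3c(=O)c2-c2c(OCc3ccccc3)cc(O[Si](C(C)C)(C(C)C)C(C)C)c(Br)c2OCc2ccccc2)cc1 | intermediate
18 | 3-[2,6-bis(benzyloxy)-3-bromo-4-hydroxyphenyl]-5-hydroxy-7-methoxy-2-(4-methoxyphenyl)-4H-chromen-4-one | COc1ccc(-c2oc3cc(OC)cc(O)c3c(=O)c2-c2c(OCc3ccccc3)cc(O)c(Br)c2OCc2ccccc2)cc1 | intermediate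
19 | 3-[2,6-bis(benzyloxy)-3-(1-ethoxyethenyl)-4-hydroxyphenyl]-5-hydroxy-7-methoxy-2-(4-methoxyphenyl)-4H-chromen-4-one | COc1ccc(-c2oc3cc(OC)cc(O)c3c(=O)c2-c2c(OCc3ccccc3)cc(O)c(C(=C)OCC)c2OCc2ccccc2)cc1 | intermediate (not isolated)
20 | 3-[3-acetyl-2,6-bis(benzyloxy)-4-hydroxyphenyl]-5-hydroxy-7-methoxy-2-(4-methoxyphenyl)-4H-chromen-4-one | COc1ccc(-c2oc3cc(OC)cc(O)c3c(=O)c2-c2c(OCc3ccccc3)cc(O)c(C(C)=O)c2OCc2ccccc2)cc1 | intermediate
21 | 3-{2,6-bis(benzyloxy)-3-[(2E)-3-(dimethylamino)prop-2-enoyl]-4-hydroxyphenyl}-5-hydroxy-7-methoxy-2-(4-methoxyphenyl)-4H-chromen-4-one | COc1ccc(-c2oc3cc(OC)cc(O)c3c(=O)c2-c2c(OCc3ccccc3)cc(O)c(C(=O)/C=C/N(C)C)c2OCc2ccccc2)cc1 | intermediate (not isolated)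
22 | 5,7-bis(benzyloxy)-6-[5-hydroxy-7-methoxy-2-(4-methoxyphenyl)-4-oxo-4H-chromen-3-yl]-4H-chromen-4-one | COc1ccc(-c2oc3cc(OC)cc(O)c3c(=O)c2-c2c(OCc3ccccc3)cc3occc(=O)c3c2OCc2ccccc2)cc1 | intermediate
23 | [4-(benzyloxy)phenyl]boronic acid | OB(O)c1ccc(OCc2ccccc2)cc1 | starting material
24 | (2R)-5,7-bis(benzyloxy)-2-[4-(benzyloxy)phenyl]-6-[5-hydroxy-7-methoxy-2-(4-methoxyphenyl)-4-oxo-4H-chromen-3-yl]-2,3-dihydro-4H-chromen-4-one | COc1ccc(-c2oc3cc(OC)cc(O)c3c(=O)c2-c2c(OCc3ccccc3)cc3c(c2OCc2ccccc2)C(=O)C[C@H](c2ccc(OCc4ccccc4)cc2)O3)cc1 | intermediate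
25 | (2R)-5,7-dihydroxy-2-(4-hydroxyphenyl)-6-[5-hydroxy-7-methoxy-2-(4-methoxyphenyl)-4-oxo-4H-chromen-3-yl]-2,3-dihydro-4H-chromen-4-one (CNP0292254.1) | COc1ccc(-c2oc3cc(OC)cc(O)c3c(=O)c2-c2c(O)cc3c(c2O)C(=O)C[C@H](c2ccc(O)cc2)O3)cc1 | target

**Totals**

Total step count: 14. Longest linear sequence: 14 steps (1 → 25); 10, 13 and 23 are commercial and enter directly.

**Steps most likely to fail**

Step 8. C-Acylation at the ketene carbon may be slow because the α-aryl group carries two ortho benzyloxy groups. The aroylketene would then be lost to dimerisation or, with traces of water, to decarboxylation, and long heating could let benzyl or silyl groups migrate. The fallback sets out from aldehyde 7 (isolated after the hydrolysis stage of step 5) and returns at 16. Condensation of 7 with hydroxylamine (NH2OH·HCl, NaOAc, EtOH) would give the aldoxime F1, and dehydration with acetic anhydride at 100 °C the arylacetonitrile F2. A Hoesch reaction of F2 with phloroglucinol 13 (ZnCl2, HCl gas, Et2O, 0 °C, then aqueous hydrolysis) would give the deoxybenzoin F3, which forms C4–C4a under conditions that benzyl aryl ethers tolerate. Heating F3 with excess 4-methoxybenzoyl chloride 10, DBU and pyridine should effect O-aroylation, Baker–Venkataraman acyl shift and cyclodehydration to the bis(4-methoxybenzoate) F4. Here the crowded C2–C3 bond is made by an intramolecular acyl transfer. Pyrrolidine in CH2Cl2 would then cleave the two phenolic esters to give 16.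

Step 13. The electron-rich 5,7-dialkoxychromone may convert poorly, facial discrimination next to the bulky C6 substituent may be insufficient, or the product may open by retro-oxa-Michael reaction at 60 °C and lose enantiopurity. The fallback sets out from 20 and returns at 24. Claisen–Schmidt condensation of 20 with 4-(benzyloxy)benzaldehyde (KOH, EtOH/THF, rt) would give the 2'-hydroxychalcone F5. Sodium acetate in refluxing ethanol should close it by oxa-Michael addition to the racemic flavanone F6. Preparative HPLC on a chiral stationary phase would then separate 24 from its (2S)-enantiomer F7.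

Step 11. Oxidative addition and transmetalation may be slow at a bromide flanked by a hydroxyl and a benzyloxy group on an electron-rich ring, with protodebromination or catalyst deactivation by the free phenols taking over. The fallback sets out from 18 and returns at 20. Suzuki–Miyaura coupling of 18 with isopropenylboronic acid pinacol ester (Pd(OAc)2, SPhos, K3PO4, toluene/H2O, 90 °C), a catalyst system suited to hindered electron-rich bromides, would give the isopropenyl arene F8. Lemieux–Johnson cleavage of its 1,1-disubstituted alkene (OsO4 cat., NaIO4, 2,6-lutidine, dioxane/H2O) would give 20.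

**Further compounds**

F1 | step 8 | 2-{2,6-bis(benzyloxy)-3-bromo-4-[(triisopropylsilyl)oxy]phenyl}acetaldehyde oxime (E/Z) | ON=CCc1c(OCc2ccccc2)cc(O[Si](C(C)C)(C(C)C)C(C)C)c(Br)c1OCc1ccccc1
F2 | step 8 | 2-{2,6-bis(benzyloxy)-3-bromo-4-[(triisopropylsilyl)oxy]phenyl}acetonitrile | N#CCc1c(OCc2ccccc2)cc(O[Si](C(C)C)(C(C)C)C(C)C)c(Br)c1OCc1ccccc1
F3 | step 8 | 2-{2,6-bis(benzyloxy)-3-bromo-4-[(triisopropylsilyl)oxy]phenyl}-1-(2,4,6-trihydroxyphenyl)ethan-1-one | O=C(Cc1c(OCc2ccccc2)cc(O[Si](C(C)C)(C(C)C)C(C)C)c(Br)c1OCc1ccccc1)c1c(O)cc(O)cc1O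
F4 | step 8 | 3-{2,6-bis(benzyloxy)-3-bromo-4-[(triisopropylsilyl)oxy]phenyl}-2-(4-methoxyphenyl)-4-oxo-4H-chromene-5,7-diyl bis(4-methoxybenzoate) | COc1ccc(-c2oc3cc(OC(=O)c4ccc(OC)cc4)cc(OC(=O)c4ccc(OC)cc4)c3c(=O)c2-c2c(OCc3ccccc3)cc(O[Si](C(C)C)(C(C)C)C(C)C)c(Br)c2OCc2ccccc2)cc1
F5 | step 13 | 3-{2,6-bis(benzyloxy)-3-[(2E)-3-[4-(benzyloxy)phenyl]prop-2-enoyl]-4-hydroxyphenyl}-5-hydroxy-7-methoxy-2-(4-methoxyphenyl)-4H-chromen-4-one | COc1ccc(-c2oc3cc(OC)cc(O)c3c(=O)c2-c2c(OCc3ccccc3)cc(O)c(C(=O)/C=C/c3ccc(OCc4ccccc4)cc3)c2OCc2ccccc2)cc1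
F6 | step 13 | racemic 5,7-bis(benzyloxy)-2-[4-(benzyloxy)phenyl]-6-[5-hydroxy-7-methoxy-2-(4-methoxyphenyl)-4-oxo-4H-chromen-3-yl]-2,3-dihydro-4H-chromen-4-one | COc1ccc(-c2oc3cc(OC)cc(O)c3c(=O)c2-c2c(OCc3ccccc3)cc3c(c2OCc2ccccc2)C(=O)CC(c2ccc(OCc4ccccc4)cc2)O3)cc1
F7 | step 13 | (2S)-5,7-bis(benzyloxy)-2-[4-(benzyloxy)phenyl]-6-[5-hydroxy-7-methoxy-2-(4-methoxyphenyl)-4-oxo-4H-chromen-3-yl]-2,3-dihydro-4H-chromen-4-one | COc1ccc(-c2oc3cc(OC)cc(O)c3c(=O)c2-c2c(OCc3ccccc3)cc3c(c2OCc2ccccc2)C(=O)C[C@@H](c2ccc(OCc4ccccc4)cc2)O3)cc1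
F8 | step 11 | 3-[2,6-bis(benzyloxy)-4-hydroxy-3-(prop-1-en-2-yl)phenyl]-5-hydroxy-7-methoxy-2-(4-methoxyphenyl)-4H-chromen-4-one | COc1ccc(-c2oc3cc(OC)cc(O)c3c(=O)c2-c2c(OCc3ccccc3)cc(O)c(C(C)=C)c2OCc2ccccc2)cc1
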